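## Retrosynthetic overview

- Target ⇒ (−)-lariciresinol + caffeic acid: ester C–O bond, made by Mitsunobu reaction at the only aliphatic OH, with no protecting groups.
- (−)-Lariciresinol ⇒ (S,S)-secoisolariciresinol: ring C2–O1 bond by dehydrogenative oxa-cyclisation through a p-quinone methide (key step, sets C2).
- (S,S)-Secoisolariciresinol ⇒ (S,S)-dibenzylsuccinic acid ⇒ achiral (E,E)-bis(arylidene)succinic acid: double asymmetric hydrogenation sets C3 and C4.
- Bis(arylidene)succinic acid ⇒ 2 × O-benzylvanillin + diethyl succinate (double Stobbe condensation).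
- Rings: the three arenes are bought; the oxolane is the only ring built, in the penultimate step.

Assumption: the SMILES fixes the (2R,3S,4S)-oxolane, i.e. the caffeate of (−)-lariciresinol; in step 2 the ligand antipode is the one that a scouting run shows to give the (2S,3S)-acid.

## Route

Step 1
Reactants: 1 4-(benzyloxy)-3-methoxybenzaldehyde (2.2 equiv); 2 diethyl succinate
Product: 4 (2E,3E)-2,3-bis{[4-(benzyloxy)-3-methoxyphenyl]methylidene}butanedioic acid, via mono-arylidene half-ester 3 (not isolated)
Conditions: NaOEt (4.5 equiv), EtOH, reflux, 1 added in two portions; aq. HCl; recrystallise from AcOH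
Reagents that add atoms: none
Why: Double Stobbe condensation (aldol, γ-lactonisation and E1cB ring opening, run twice, the classical fulgenic-acid synthesis) gives the thermodynamically preferred E,E-diacid with each aryl anti to its own CO2H; no stereocentre is formed and 40–50% is expected from very cheap inputs.

Step 2
Reactants: 4
Product: 6 (2S,3S)-2,3-bis[(4-hydroxy-3-methoxyphenyl)methyl]butanedioic acid, via O-benzylated SS-diacid 5 (not isolated)
Conditions: [Ir(cod)(SIPHOX)]BArF (2 mol %, axis and oxazoline centre of like configuration, the enantiomer that gives 5), H2 (20 bar), Et3N (0.5 equiv), MeOH/THF, 45 °C; then AcOH (1 equiv), 10% Pd/C, H2 (1 atm), rt; recrystallise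
Reagents that add atoms: none
Why: Proposed new method: double carboxylate-directed Ir-catalysed asymmetric hydrogenation of a cross-conjugated 2,3-bis(arylidene)succinic acid. Each C=C is an (E)-α-substituted, electron-rich cinnamic acid carrying its own CO2H, so each should bind the Ir dihydride through its carboxylate and insert with the same catalyst-controlled face; the diene is twisted out of conjugation, so the two alkenes behave as independent trisubstituted acrylic acids, and the second reduction is of an α-sec-alkyl cinnamic acid. Two identical face selections give the C2-symmetric (2S,3S) acid, which sets C3 and C4 of the target; mismatched events end as separable meso acid and so raise the ee of the C2 product. The closest known reactions are Ir–spiro-phosphine-oxazoline and Ru–BINAP hydrogenation of α-alkyl and α-branched cinnamic acids and Rh-catalysed hydrogenation of mono-arylidenesuccinate half-esters. The benzyl ethers are then removed by ordinary Pd/C hydrogenolysis once the amine is neutralised.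

Step 3
Reactants: 6
Product: 7 (+)-secoisolariciresinol [(2S,3S)-2,3-bis[(4-hydroxy-3-methoxyphenyl)methyl]butane-1,4-diol]
Conditions: BH3·SMe2 (6 equiv), THF, 0 → 50 °C; MeOH, then aq. work-up
Reagents that add atoms: none
Why: Borane reduction of carboxylic acids through acyloxyboranes is fast and tolerates free phenols (aryl borates are cleaved on methanolysis), and the non-basic conditions leave the two α-stereocentres untouched.

Step 4
Reactants: 7
Product: 9 (−)-lariciresinol, via p-quinone methide 8 (not isolated)
Conditions: DDQ (0.75 equiv, added over 1 h), 1,4-dioxane, 20 °C; unreacted 7 recovered and recycled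
Reagents that add atoms: none
Why: Quinone dehydrogenation of a p-hydroxybenzyl C–H (the two benzylic sites of C2-symmetric 7 are homotopic) gives quinone methide 8, and the δ-hydroxyl adds 5-exo to the methide carbon (intramolecular oxa-1,6-addition) to form the C2–O1 bond. The aryl group ends trans to the neighbouring CH2OH (least-strained transition state and also the thermodynamic isomer), which fixes C2 as R, while the 3,4-cis relation is carried from the S,S backbone. Sub-stoichiometric oxidant keeps the second closure to the furofuran low; about 45% per pass and about 80% on recovered 7 are expected.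

Step 5
Reactants: 9; 10 caffeic acid (1.2 equiv)
Product: 11 [(2R,3S,4S)-2-(4-hydroxy-3-methoxyphenyl)-4-[(4-hydroxy-3-methoxyphenyl)methyl]oxolan-3-yl]methyl (2E)-3-(3,4-dihydroxyphenyl)prop-2-enoate
Conditions: PPh3 (1.5 equiv), DIAD (1.5 equiv), THF, 0 °C → rt
Reagents that add atoms: none
Why: Mitsunobu esterification activates only the single aliphatic OH as its alkoxyphosphonium ion, and the carboxylate of 10 (pKa about 4.5) is the only pronucleophile acidic enough to be alkylated ahead of the phenols (pKa about 10); the acid is never turned into an acylating agent, so no phenol is acylated, and the reacting CH2 carries no stereocentre while the E-alkene is untouched.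

## Compound list

1 | 4-(benzyloxy)-3-methoxybenzaldehyde (O-benzylvanillin) | COc1cc(C=O)ccc1OCc1ccccc1 | starting material
2 | diethyl succinate | CCOC(=O)CCC(=O)OCC | starting material
3 | (3E)-4-[4-(benzyloxy)-3-methoxyphenyl]-3-(ethoxycarbonyl)but-3-enoic acid (present as its sodium salt) | COc1cc(/C=C(/C(=O)OCC)\CC(=O)O)ccc1OCc1ccccc1 | intermediate (not isolated)
4 | (2E,3E)-2,3-bis{[4-(benzyloxy)-3-methoxyphenyl]methylidene}butanedioic acid | COc1cc(/C=C(/C(=O)O)\C(C(=O)O)=C/c2ccc(OCc3ccccc3)c(OC)c2)ccc1OCc1ccccc1 | intermediate
5 | (2S,3S)-2,3-bis{[4-(benzyloxy)-3-methoxyphenyl]methyl}butanedioic acid | COc1cc(C[C@H](C(=O)O)[C@@H](C(=O)O)Cc2ccc(OCc3ccccc3)c(OC)c2)ccc1OCc1ccccc1 | intermediate (not isolated)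
6 | (2S,3S)-2,3-bis[(4-hydroxy-3-methoxyphenyl)methyl]butanedioic acid | COc1cc(C[C@H](C(=O)O)[C@@H](C(=O)O)Cc2ccc(O)c(OC)c2)ccc1O | intermediate
7 | (+)-secoisolariciresinol, (2S,3S)-2,3-bis[(4-hydroxy-3-methoxyphenyl)methyl]butane-1,4-diol | COc1cc(C[C@H](CO)[C@@H](CO)Cc2ccc(O)c(OC)c2)ccc1O | intermediate
8 | p-quinone methide of 7 (one guaiacyl unit as 4-ylidene-2-methoxycyclohexa-2,5-dien-1-one, backbone configuration as in 7, methide geometry not defined) | COC1=CC(=C[C@H](CO)[C@@H](CO)Cc2ccc(O)c(OC)c2)C=CC1=O | intermediate (not isolated)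
9 | (−)-lariciresinol, 4-[(2R,3S,4S)-4-[(4-hydroxy-3-methoxyphenyl)methyl]-3-(hydroxymethyl)oxolan-2-yl]-2-methoxyphenol | COc1cc(C[C@@H]2CO[C@@H](c3ccc(O)c(OC)c3)[C@@H]2CO)ccc1O | intermediate
10 | caffeic acid, (2E)-3-(3,4-dihydroxyphenyl)prop-2-enoic acid | OC(=O)/C=C/c1ccc(O)c(O)c1 | starting material
11 | [(2R,3S,4S)-2-(4-hydroxy-3-methoxyphenyl)-4-[(4-hydroxy-3-methoxyphenyl)methyl]oxolan-3-yl]methyl (2E)-3-(3,4-dihydroxyphenyl)prop-2-enoate (CNP0132883.1) | COc1cc(C[C@@H]2CO[C@@H](c3ccc(O)c(OC)c3)[C@@H]2COC(=O)/C=C/c2ccc(O)c(O)c2)ccc1O | target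

## Step count and risks

Total steps: 5. Longest linear sequence: 5 steps (1 + 2 → 4 → 6 → 7 → 9 → 11).

Three steps most likely to fail:

1. Step 2, the new double hydrogenation (it may stall after one C=C, give much meso acid, or give modest ee). The fallback uses known auxiliary chemistry, sets out from 1 and comes back at 7, replacing steps 1–3. Aldehyde 1 is converted by reductive Knoevenagel reaction with Meldrum's acid in HCO2H/Et3N at 100 °C into 3-[4-(benzyloxy)-3-methoxyphenyl]propanoic acid F1. F1 is attached (PivCl, Et3N, LiCl, THF) to (R)-4-isopropyloxazolidin-2-one to give the N-acyl oxazolidinone F2. Oxidative homocoupling of its lithium enolate (LDA, THF, −78 °C, then TiCl4) gives the (2S,3S)-dibenzylsuccinyl bis-imide F3; the mirror-image auxiliary is documented to give the R,R series. LiBH4 in THF/MeOH releases the auxiliary and gives O,O'-dibenzyl-(S,S)-secoisolariciresinol F4, and H2 with Pd/C in EtOAc/MeOH then gives 7.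

2. Step 4, mono-selective oxidative ring closure (a statistical limit between the two equivalent benzylic sites, over-oxidation to the furofuran or at the new C2–H, and competing aryltetralin formation). The fallback sets out from 7 and comes back at 9. Diol 7 is oxidised exhaustively (DDQ 2.2 equiv, dioxane) to (−)-pinoresinol F5, in which both benzylic positions are closed and no site selectivity is needed. One benzylic C–O bond is then opened by hydrogenolysis (H2 1 atm, 10% Pd/C, EtOAc/MeOH, stopped after one equivalent of H2) to give 9; any over-reduced 7 goes back to the oxidation.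

3. Step 5, Mitsunobu esterification with a free catechol and free phenols on a β-branched CH2OH (phenol O-alkylation, catechol oxidation by the azo reagent, or sluggish displacement). The fallback sets out from 9 and comes back at 11, building the cinnamate C=C last. Alcohol 9 is heated with Meldrum's acid (1.05 equiv, toluene, 90 °C) to give the hydrogen malonate of (−)-lariciresinol F6; the aliphatic OH is expected to react ahead of the hindered guaiacyl OH groups. F6 then undergoes Knoevenagel–Doebner condensation with 3,4-dihydroxybenzaldehyde (pyridine, cat. piperidine, 55 °C) with loss of CO2 to give 11 as the E-ester.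

## Further compounds

F1 | step 2 | 3-[4-(benzyloxy)-3-methoxyphenyl]propanoic acid | COc1cc(CCC(=O)O)ccc1OCc1ccccc1
F2 | step 2 | (4R)-3-{3-[4-(benzyloxy)-3-methoxyphenyl]propanoyl}-4-(propan-2-yl)-1,3-oxazolidin-2-one | COc1cc(CCC(=O)N2C(=O)OC[C@H]2C(C)C)ccc1OCc1ccccc1
F3 | step 2 | (2S,3S)-2,3-bis{[4-(benzyloxy)-3-methoxyphenyl]methyl}-1,4-bis[(4R)-2-oxo-4-(propan-2-yl)-1,3-oxazolidin-3-yl]butane-1,4-dione | COc1cc(C[C@H](C(=O)N2C(=O)OC[C@H]2C(C)C)[C@@H](C(=O)N2C(=O)OC[C@H]2C(C)C)Cc2ccc(OCc3ccccc3)c(OC)c2)ccc1OCc1ccccc1
F4 | step 2 | (2S,3S)-2,3-bis{[4-(benzyloxy)-3-methoxyphenyl]methyl}butane-1,4-diol | COc1cc(C[C@H](CO)[C@@H](CO)Cc2ccc(OCc3ccccc3)c(OC)c2)ccc1OCc1ccccc1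
F5 | step 4 | (−)-pinoresinol | COc1cc([C@@H]2OC[C@@H]3[C@H]2CO[C@H]3c2ccc(O)c(OC)c2)ccc1O
F6 | step 5 | 3-{[(2R,3S,4S)-2-(4-hydroxy-3-methoxyphenyl)-4-[(4-hydroxy-3-methoxyphenyl)methyl]oxolan-3-yl]methoxy}-3-oxopropanoic acid | COc1cc(C[C@@H]2CO[C@@H](c3ccc(O)c(OC)c3)[C@@H]2COC(=O)CC(=O)O)ccc1O
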